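Ring B of the target is a cyclohex-2-enone (C7 ketone, C8=C9) whose quaternary C10 (methyl, ester chain) lies next to C5, which carries the isopropenyl group cis to that methyl. This 4,4,5-trisubstituted enone is disconnected by an asymmetric [4+2] cycloaddition of a 1-amino-3-siloxybutadiene with (E)-2,4-dimethylpenta-2,4-dienal. One operation closes ring B, forms C5–C6 and C9–C10 and sets both stereocentres; the formyl group becomes the handle for C1–C3 and the masked enone the anchor for ring C. The hydroxyquinone is then fused on by a sulfonyl tetronate annulation, oxidation and O-demethylation.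

Key step: step 2

Numbering: skeletal atoms are labelled as in an abietane (ring B = C5–C10; ring C = C8, C9, C11–C14; C1–C3 = ester chain).
Assumption: the (R,R)-diol is taken to shield the enal face that leads to (5S,10S); if the sense of induction is the opposite one, the (S,S)-antipode is used with no other change.

Step 1
Reactants: 1 methacrolein (2-methylprop-2-enal); 2 2-(triphenyl-λ5-phosphanylidene)propanal
Product: 3 (2E)-2,4-dimethylpenta-2,4-dienal
Conditions: 1 (2 equiv), toluene, BHT (cat.), 90 °C, sealed vessel; distillation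
Reagents that add atoms: none
Why: Wittig olefination with a formyl-stabilised ylide gives the (E)-2-methyl enal (formyl trans to the new alkenyl group), and the excess of the volatile, more electrophilic aldehyde 1 keeps the ylide from homologating the product dienal.

Step 2
Reactants: 3 (2E)-2,4-dimethylpenta-2,4-dienal; 4 (E)-1-(dimethylamino)-3-[(tert-butyldimethylsilyl)oxy]buta-1,3-diene
Product: 5 (1S,2R,6S)-4-[(tert-butyldimethylsilyl)oxy]-2-(dimethylamino)-1-methyl-6-(prop-1-en-2-yl)cyclohex-3-ene-1-carbaldehyde
Conditions: (R,R)-1-naphthyl-TADDOL (20 mol %), 4 (1.5 equiv), toluene, −40 °C, 48–72 h; concentrated cold, used crude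
Reagents that add atoms: none
Why: This is a hydrogen-bond-catalysed Diels–Alder cycloaddition of an aminosiloxydiene with an enal, the closest known case being the same catalysis with α-substituted acroleins: one hydroxyl of the diol binds the formyl oxygen, and the diene adds in a concerted, asynchronous, endo [4+2] step in which its CH2 terminus (C6) leads at the β-carbon (C5) and the amino-bearing carbon (C9) closes onto the α-carbon (C10). Ring B is closed by this intermolecular suprafacial–suprafacial cycloaddition, both ring bonds (C5–C6 and C9–C10) forming in the same step. The cis relation of the C5 isopropenyl and the C10 methyl is a copy of the E geometry of 3, the absolute configuration at C5 and C10 comes from the aryl wall of the diol that blocks one face of the bound enal, and the C9 centre (amino cis to formyl) follows from the endo transition state and is erased in step 5. Regioselectivity is secured by the push–pull polarisation of the diene, and site selectivity for the α,β over the γ,δ double bond by the fact that only the former is directly conjugated to the activated formyl group while the isopropenyl group is twisted out of conjugation by allylic strain against the C2 methyl. Selectivity for C=C over C=O addition rests on the α-methyl enal pattern, which steers these catalysts to the carbocyclic pathway. Because the trisubstituted enal 3 is a slower dienophile than an α-substituted acrolein, the reaction is run warmer and more concentrated than for those substrates, the uncatalysed background being correspondingly slow.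

Step 3
Reactants: 5 (cycloadduct aldehyde); 6 methyl 2-(triphenyl-λ5-phosphanylidene)acetate
Product: 7 methyl (2E)-3-[(1S,2R,6S)-4-[(tert-butyldimethylsilyl)oxy]-2-(dimethylamino)-1-methyl-6-(prop-1-en-2-yl)cyclohex-3-en-1-yl]prop-2-enoate
Conditions: 6 (1.5 equiv), toluene, 70 °C; filtration through Et3N-deactivated silica
Reagents that add atoms: none
Why: Wittig olefination of the neopentyl-type aldehyde with an ester-stabilised ylide gives the (E)-enoate under neutral conditions that leave the silyl enol ether and the tertiary amine intact, and C10 cannot epimerise because it is quaternary.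

Step 4
Reactants: 7 (enoate)
Product: 8 methyl 3-[(1S,2R,6S)-4-[(tert-butyldimethylsilyl)oxy]-2-(dimethylamino)-1-methyl-6-(prop-1-en-2-yl)cyclohex-3-en-1-yl]propanoate
Conditions: [(Ph3P)CuH]6 (0.5 equiv), degassed toluene, H2O (3 equiv), rt
Reagents that add atoms: none
Why: Conjugate reduction by the phosphine-stabilised hydride of monovalent copper is specific for the electron-poor enoate C=C, so the isopropenyl group, the silyl enol ether and the ester carbonyl are untouched, and keeping the ring enone masked at this stage removes it as a competing acceptor.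

Step 5
Reactants: 8 (saturated ester)
Product: 10 methyl 3-[(1R,6S)-1-methyl-4-oxo-6-(prop-1-en-2-yl)cyclohex-2-en-1-yl]propanoate, via β-amino ketone 9 (not isolated)
Conditions: 1 M aq. HCl, THF, 0 °C to rt; NaHCO3 work-up
Reagents that add atoms: none
Why: Acid hydrolysis of the silyl enol ether gives the β-amino ketone 9, which loses dimethylamine by β-elimination (E1cB type) to the conjugated C8=C9 enone, while C5 and C10 are not enolisable and keep their configuration.

Step 6
Reactants: 11 ethyl 2-acetyl-3-methylbutanoate (ethyl 2-isopropylacetoacetate)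
Product: 13 4-hydroxy-3-(propan-2-yl)furan-2(5H)-one (3-isopropyltetronic acid), via γ-bromo keto ester 12 (not isolated)
Conditions: Br2 (1.0 equiv), CHCl3, 0 °C to rt, 16 h; concentrate; neat, 120 °C
Reagents that add atoms: none
Why: In this classical tetronic acid synthesis, bromination under HBr equilibration ends on the terminal methyl group, and on heating the ester oxygen displaces bromide (5-exo-tet lactonisation) with loss of bromoethane to give the enolised lactone.

Step 7
Reactants: 13 (3-isopropyltetronic acid)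
Product: 14 4-methoxy-3-(propan-2-yl)furan-2(5H)-one
Conditions: Me2SO4, K2CO3, acetone, reflux
Reagents that add atoms: dimethyl sulfate, COS(=O)(=O)OC
Why: O-Alkylation of the vinylogous acid with a hard methylating agent and a weak base gives the methyl tetronate, C-alkylation being disfavoured at the isopropyl-bearing C3.

Step 8
Reactants: 14 (methyl tetronate)
Product: 15 4-methoxy-5-(phenylsulfanyl)-3-(propan-2-yl)furan-2(5H)-one (racemic)
Conditions: LiN(i-Pr)2 (2.1 equiv), THF, −78 °C; PhSSPh (1.05 equiv); aq. NH4Cl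
Reagents that add atoms: diphenyl disulfide, c1ccc(SSc2ccccc2)cc1
Why: γ-Deprotonation of the tetronate at C5 gives an aromatic 2-oxidofuran that is sulfenylated at C5 by the disulfide, and the second equivalent of base holds the more acidic product as its anion so that proton exchange and double sulfenylation are suppressed.

Step 9
Reactants: 15 (sulfide)
Product: 16 5-(benzenesulfonyl)-4-methoxy-3-(propan-2-yl)furan-2(5H)-one (racemic)
Conditions: mCPBA (2.2 equiv), CH2Cl2, 0 °C to rt
Reagents that add atoms: 3-chloroperoxybenzoic acid, O=C(OO)c1cccc(Cl)c1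
Why: Peracid oxidation of the sulfide through the sulfoxide to the sulfone is much faster than epoxidation of the electron-poor, fully substituted butenolide alkene.

Step 10
Reactants: 10 (enone); 16 (sulfonyl tetronate)
Product: 19 methyl 3-[(1S,2S)-5,8-dihydroxy-7-methoxy-1-methyl-4-oxo-6-(propan-2-yl)-2-(prop-1-en-2-yl)-1,2,3,4-tetrahydronaphthalen-1-yl]propanoate, via Michael adduct 17 (not isolated), via diketone tautomer 18 (not isolated)
Conditions: 16 (1.2 equiv), LiOt-Bu (1.05 equiv relative to 16), THF, −78 °C; then 10, −78 °C to 50 °C; aq. NH4Cl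
Reagents that add atoms: none
Why: Proposed new method: the lithiated sulfonyl tetronate, a soft and stabilised 2-oxidofuran anion, should add through its sulfonyl-bearing carbon to the β-carbon C9 of enone 10 (Michael addition, giving 17 as its enolate), the C8 enolate should then attack the lactone carbonyl (Dieckmann-type 6-exo-trig closure of ring C), and collapse of the tetrahedral intermediate with loss of benzenesulfinate should give diketone 18, which enolises to the aromatic hydroquinone 19 with C11 from the sulfonyl carbon and C14 from the lactone carbonyl; the closest known reaction is the Hauser–Kraus annulation of 3-sulfonylphthalides with cyclohexenones, from which this step differs in that the donor has no fused benzene ring and the acceptor carries a quaternary carbon next to its β-position, and pre-forming the donor anion with no excess base keeps C6 and the ester α-carbon of 10 from being deprotonated, so C5 and C10 are untouched.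

Step 11
Reactants: 19 (hydroquinone)
Product: 20 methyl 3-[(1S,2S)-7-methoxy-1-methyl-4,5,8-trioxo-6-(propan-2-yl)-2-(prop-1-en-2-yl)-1,2,3,4,5,8-hexahydronaphthalen-1-yl]propanoate
Conditions: Ag2O (3 equiv), MgSO4, Et2O, rt
Reagents that add atoms: none
Why: Two-electron oxidation of the electron-rich hydroquinone to the p-quinone by Ag2O is a mild, neutral, heterogeneous dehydrogenation that leaves the alkene, the ester and both stereocentres alone.

Step 12
Reactants: 20 (methoxyquinone)
Product: 21 methyl 3-[(1S,2S)-7-hydroxy-1-methyl-4,5,8-trioxo-6-(propan-2-yl)-2-(prop-1-en-2-yl)-1,2,3,4,5,8-hexahydronaphthalen-1-yl]propanoate (target)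
Conditions: LiOH (1.1 equiv), THF/H2O, 0 °C; then 1 M HCl
Reagents that add atoms: lithium hydroxide, [Li+].[OH-]
Why: Addition–elimination of hydroxide at C12 of the methoxyquinone (a vinylogous ester activated by the C14 carbonyl through C13 and by the adjacent C11 carbonyl) is far faster than saponification of the aliphatic methyl ester, and the single equivalent of base is consumed as the acidic hydroxyquinone forms, so the ester and the C5 and C10 centres survive.

Compound list
1 | methacrolein (2-methylprop-2-enal) | C=C(C)C=O | starting material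
2 | 2-(triphenyl-λ5-phosphanylidene)propanal | CC(C=O)=P(c1ccccc1)(c1ccccc1)c1ccccc1 | starting material
3 | (2E)-2,4-dimethylpenta-2,4-dienal | O=C/C(C)=C/C(C)=C | intermediate
4 | (E)-1-(dimethylamino)-3-[(tert-butyldimethylsilyl)oxy]buta-1,3-diene | CN(C)/C=C/C(=C)O[Si](C)(C)C(C)(C)C | starting material
5 | (1S,2R,6S)-4-[(tert-butyldimethylsilyl)oxy]-2-(dimethylamino)-1-methyl-6-(prop-1-en-2-yl)cyclohex-3-ene-1-carbaldehyde (amino cis to formyl, isopropenyl cis to methyl) | C=C(C)[C@@H]1CC(O[Si](C)(C)C(C)(C)C)=C[C@@H](N(C)C)[C@@]1(C)C=O | intermediate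
6 | methyl 2-(triphenyl-λ5-phosphanylidene)acetate | COC(=O)C=P(c1ccccc1)(c1ccccc1)c1ccccc1 | starting material
7 | methyl (2E)-3-[(1S,2R,6S)-4-[(tert-butyldimethylsilyl)oxy]-2-(dimethylamino)-1-methyl-6-(prop-1-en-2-yl)cyclohex-3-en-1-yl]prop-2-enoate | C=C(C)[C@@H]1CC(O[Si](C)(C)C(C)(C)C)=C[C@@H](N(C)C)[C@@]1(C)/C=C/C(=O)OC | intermediate
8 | methyl 3-[(1S,2R,6S)-4-[(tert-butyldimethylsilyl)oxy]-2-(dimethylamino)-1-methyl-6-(prop-1-en-2-yl)cyclohex-3-en-1-yl]propanoate | C=C(C)[C@@H]1CC(O[Si](C)(C)C(C)(C)C)=C[C@@H](N(C)C)[C@@]1(C)CCC(=O)OC | intermediate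
9 | methyl 3-[(1S,2R,6S)-2-(dimethylamino)-1-methyl-4-oxo-6-(prop-1-en-2-yl)cyclohexyl]propanoate | C=C(C)[C@@H]1CC(=O)C[C@@H](N(C)C)[C@@]1(C)CCC(=O)OC | intermediate
10 | methyl 3-[(1R,6S)-1-methyl-4-oxo-6-(prop-1-en-2-yl)cyclohex-2-en-1-yl]propanoate | C=C(C)[C@@H]1CC(=O)C=C[C@@]1(C)CCC(=O)OC | intermediate
11 | ethyl 2-acetyl-3-methylbutanoate | CCOC(=O)C(C(C)C)C(C)=O | starting material
12 | ethyl 4-bromo-3-oxo-2-(propan-2-yl)butanoate | CCOC(=O)C(C(C)C)C(=O)CBr | intermediate
13 | 4-hydroxy-3-(propan-2-yl)furan-2(5H)-one | CC(C)C1=C(O)COC1=O | intermediate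
14 | 4-methoxy-3-(propan-2-yl)furan-2(5H)-one | COC1=C(C(C)C)C(=O)OC1 | intermediate
15 | 4-methoxy-5-(phenylsulfanyl)-3-(propan-2-yl)furan-2(5H)-one (racemic) | COC1=C(C(C)C)C(=O)OC1Sc1ccccc1 | intermediate
16 | 5-(benzenesulfonyl)-4-methoxy-3-(propan-2-yl)furan-2(5H)-one (racemic) | COC1=C(C(C)C)C(=O)OC1S(=O)(=O)c1ccccc1 | intermediate
17 | Michael adduct: methyl 3-{2-[2-(benzenesulfonyl)-3-methoxy-5-oxo-4-(propan-2-yl)-2,5-dihydrofuran-2-yl]-1-methyl-4-oxo-6-(prop-1-en-2-yl)cyclohexyl}propanoate (C5 and C10 as in 10; new centres undefined) | C=C(C)[C@@H]1CC(=O)CC(C2(S(=O)(=O)c3ccccc3)OC(=O)C(C(C)C)=C2OC)[C@@]1(C)CCC(=O)OC | intermediate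
18 | diketone tautomer: methyl 3-[7-methoxy-1-methyl-4,5,8-trioxo-6-(propan-2-yl)-2-(prop-1-en-2-yl)-1,2,3,4,4a,5,8,8a-octahydronaphthalen-1-yl]propanoate (C5 and C10 as in 10; ring-fusion centres undefined) | C=C(C)[C@@H]1CC(=O)C2C(=O)C(C(C)C)=C(OC)C(=O)C2[C@@]1(C)CCC(=O)OC | intermediate
19 | methyl 3-[(1S,2S)-5,8-dihydroxy-7-methoxy-1-methyl-4-oxo-6-(propan-2-yl)-2-(prop-1-en-2-yl)-1,2,3,4-tetrahydronaphthalen-1-yl]propanoate | C=C(C)[C@@H]1CC(=O)c2c(O)c(C(C)C)c(OC)c(O)c2[C@@]1(C)CCC(=O)OC | intermediate
20 | methyl 3-[(1S,2S)-7-methoxy-1-methyl-4,5,8-trioxo-6-(propan-2-yl)-2-(prop-1-en-2-yl)-1,2,3,4,5,8-hexahydronaphthalen-1-yl]propanoate | C=C(C)[C@@H]1CC(=O)C2=C(C(=O)C(OC)=C(C(C)C)C2=O)[C@@]1(C)CCC(=O)OC | intermediate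
21 | methyl 3-[(1S,2S)-7-hydroxy-1-methyl-4,5,8-trioxo-6-(propan-2-yl)-2-(prop-1-en-2-yl)-1,2,3,4,5,8-hexahydronaphthalen-1-yl]propanoate | C=C(C)[C@@H]1CC(=O)C2=C(C(=O)C(O)=C(C(C)C)C2=O)[C@@]1(C)CCC(=O)OC | target

Total step count: 12.
Longest linear sequence: 8 steps (1, 2, 3, 4, 5, 10, 11, 12); the donor branch (steps 6–9) joins at step 10.

Steps most likely to fail

1. Step 10 (the one step that goes beyond known chemistry). The Michael addition may stall or revert at the hindered β-carbon C9, or base may trigger a Claisen closure of the C6 enolate onto the side-chain ester before the donor adds. The fallback builds ring C by known reactions; it sets out from 10 and rejoins the route at 21.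
 - Enone 10 is α-iodinated (I2, pyridine, CH2Cl2) to methyl 3-[3-iodo-1-methyl-4-oxo-6-(prop-1-en-2-yl)cyclohex-2-en-1-yl]propanoate F1.
 - Methoxycarbonylation (Pd(OAc)2, PPh3, CO, MeOH, Et3N) gives the alkylidene β-keto ester F2, whose doubly activated C8=C9 bond overcomes the hindrance at C9.
 - A Mukaiyama–Michael addition of the kinetic trimethylsilyl enol ether of 4-methylpentan-2-one (TiCl4, CH2Cl2, −78 °C) gives the 1,5-diketone F3.
 - NaOMe in MeOH closes ring C by a dimedone-type Claisen condensation of the isobutyl ketone methylene onto the C8 ester, giving the fused cyclohexane-1,3-dione F4.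
 - Dehydrogenation with DDQ gives the resorcinol F5.
 - Teuber oxidation with ON(SO3K)2 can only attack the one free ring position, C11, and so gives hydroxyquinone 21 directly.

2. Step 2 (key step). The trisubstituted enal may react too slowly at low temperature, cycloaddition across the formyl C=O may compete under hydrogen-bond activation, or facial discrimination may be insufficient. The fallback moves stereocontrol from the catalyst to the diene; it sets out from 3 and rejoins at 10.
 - The auxiliary diene (2R,5R)-1-[(1E)-3-[(tert-butyldimethylsilyl)oxy]buta-1,3-dien-1-yl]-2,5-diphenylpyrrolidine F6 is prepared from the pyrrolidine and 4-methoxybut-3-en-2-one, followed by O-silylation (KN(SiMe3)2, TBSCl). The antipode is used if the facial sense requires it.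
 - F6 is heated with 3 in toluene (rt to 60 °C) without any hydrogen-bond donor, a thermal, auxiliary-controlled cycloaddition of a known kind, to give the auxiliary cycloadduct aldehyde F7.
 - Wittig reaction with 6 gives the enoate F8, and [(Ph3P)CuH]6 reduction gives the saturated ester F9.
 - Aqueous HCl in THF then gives enone 10 and returns the pyrrolidine for reuse.

3. Step 4. The silyl group and the amine may be lost prematurely, so that the liberated enone is over-reduced, or hydride delivery to the hindered enoate may be incomplete. The fallback separates unmasking from reduction; it sets out from 7 and rejoins at 10.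
 - Compound 7 is unmasked first (1 M HCl, THF) to the enone–enoate F10.
 - The ring ketone is protected as its dioxolane F11 (TMSOCH2CH2OTMS, TMSOTf cat., CH2Cl2, −78 °C); the ring double bond cannot migrate because C10 is quaternary.
 - The enoate alone is reduced with Mg in MeOH to the saturated ester ketal F12; the now unconjugated ring alkene and the isopropenyl group are inert to this reagent.
 - Aqueous HCl in acetone releases enone 10.

Further compounds
F1 | step 10 | methyl 3-[(1S,6S)-3-iodo-1-methyl-4-oxo-6-(prop-1-en-2-yl)cyclohex-2-en-1-yl]propanoate | C=C(C)[C@@H]1CC(=O)C(I)=C[C@@]1(C)CCC(=O)OC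
F2 | step 10 | methyl 3-(3-methoxy-3-oxopropyl)-3-methyl-6-oxo-4-(prop-1-en-2-yl)cyclohex-1-ene-1-carboxylate (C5 and C10 as in 10) | C=C(C)[C@@H]1CC(=O)C(C(=O)OC)=C[C@@]1(C)CCC(=O)OC
F3 | step 10 | methyl 3-(3-methoxy-3-oxopropyl)-3-methyl-2-(4-methyl-2-oxopentyl)-6-oxo-4-(prop-1-en-2-yl)cyclohexane-1-carboxylate (C5 and C10 as in 10) | C=C(C)[C@@H]1CC(=O)C(C(=O)OC)C(CC(=O)CC(C)C)[C@@]1(C)CCC(=O)OC
F4 | step 10 | methyl 3-[1-methyl-4,5,7-trioxo-6-(propan-2-yl)-2-(prop-1-en-2-yl)decahydronaphthalen-1-yl]propanoate (C5 and C10 as in 10) | C=C(C)[C@@H]1CC(=O)C2C(=O)C(C(C)C)C(=O)CC2[C@@]1(C)CCC(=O)OC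
F5 | step 10 | methyl 3-[(1S,2S)-5,7-dihydroxy-1-methyl-4-oxo-6-(propan-2-yl)-2-(prop-1-en-2-yl)-1,2,3,4-tetrahydronaphthalen-1-yl]propanoate | C=C(C)[C@@H]1CC(=O)c2c(O)c(C(C)C)c(O)cc2[C@@]1(C)CCC(=O)OC
F6 | step 2 | (2R,5R)-1-[(1E)-3-[(tert-butyldimethylsilyl)oxy]buta-1,3-dien-1-yl]-2,5-diphenylpyrrolidine | C=C(O[Si](C)(C)C(C)(C)C)/C=C/N1[C@@H](c2ccccc2)CC[C@@H]1c1ccccc1
F7 | step 2 | 4-[(tert-butyldimethylsilyl)oxy]-2-[(2R,5R)-2,5-diphenylpyrrolidin-1-yl]-1-methyl-6-(prop-1-en-2-yl)cyclohex-3-ene-1-carbaldehyde (ring centres as in 5) | C=C(C)[C@@H]1CC(O[Si](C)(C)C(C)(C)C)=C[C@@H](N2[C@@H](c3ccccc3)CC[C@@H]2c2ccccc2)[C@@]1(C)C=O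
F8 | step 2 | methyl (2E)-3-{4-[(tert-butyldimethylsilyl)oxy]-2-[(2R,5R)-2,5-diphenylpyrrolidin-1-yl]-1-methyl-6-(prop-1-en-2-yl)cyclohex-3-en-1-yl}prop-2-enoate (ring centres as in 7) | C=C(C)[C@@H]1CC(O[Si](C)(C)C(C)(C)C)=C[C@@H](N2[C@@H](c3ccccc3)CC[C@@H]2c2ccccc2)[C@@]1(C)/C=C/C(=O)OC
F9 | step 2 | methyl 3-{4-[(tert-butyldimethylsilyl)oxy]-2-[(2R,5R)-2,5-diphenylpyrrolidin-1-yl]-1-methyl-6-(prop-1-en-2-yl)cyclohex-3-en-1-yl}propanoate (ring centres as in 8) | C=C(C)[C@@H]1CC(O[Si](C)(C)C(C)(C)C)=C[C@@H](N2[C@@H](c3ccccc3)CC[C@@H]2c2ccccc2)[C@@]1(C)CCC(=O)OC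
F10 | step 4 | methyl (2E)-3-[1-methyl-4-oxo-6-(prop-1-en-2-yl)cyclohex-2-en-1-yl]prop-2-enoate (C5 and C10 as in 10) | C=C(C)[C@@H]1CC(=O)C=C[C@@]1(C)/C=C/C(=O)OC
F11 | step 4 | methyl (2E)-3-[8-methyl-9-(prop-1-en-2-yl)-1,4-dioxaspiro[4.5]dec-6-en-8-yl]prop-2-enoate (C5 and C10 as in 10) | C=C(C)[C@@H]1CC2(OCCO2)C=C[C@@]1(C)/C=C/C(=O)OC
F12 | step 4 | methyl 3-[8-methyl-9-(prop-1-en-2-yl)-1,4-dioxaspiro[4.5]dec-6-en-8-yl]propanoate (C5 and C10 as in 10) | C=C(C)[C@@H]1CC2(OCCO2)C=C[C@@]1(C)CCC(=O)OC
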